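**Retrosynthetic overview**
1. The target is a trans-(2R,3R)-2-aryl-3-methyl-2,3-dihydro-1,4-benzodioxine. Ring A is the benzo ring (5-OMe, 7-E-propenyl), ring B the dioxane ring (O1, C2, C3, O4), and ring C the 4-hydroxy-3,5-dimethoxyphenyl group on C2.
2. The final disconnection is O1–C2. Ring B opens to an unprotected seco-diphenol with a plain CH2 at C2 and only the C3 stereocentre. A laccase (multicopper oxidase) with O2 removes two hydrogens, ring B closes, and C2 is set.
3. Enabling feature: the free OH on C4 of ring C is para to the benzylic carbon C2, so ring C can be dehydrogenated to a p-quinone methide that is electrophilic exactly at C2. The OH on C8a of ring A is held by the C4a–O4–C3 tether within six-ring distance of C2.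
4. In the seco-diphenol, the E-propenyl group comes from a Suzuki–Miyaura coupling at C7–Br and O1 from Baeyer–Villiger oxidation of an ortho-formyl group. The C3–O4 bond comes from Mitsunobu inversion of an (S)-1-arylpropan-2-ol with 5-bromo-2-hydroxy-3-methoxybenzaldehyde. That alcohol comes from the ring C Grignard reagent and (S)-propylene oxide, the only source of chirality.
5. Ring order: rings A and C are bought as arenes. Ring B is the only ring formed, and it is formed last.

Key step: step 6

Assumption: the commercial fungal laccase oxidises phenols by outer-sphere electron transfer at a surface-exposed copper site, so it is taken to accept the seco-diphenol despite its size.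

**Step 1**
Reactants: 1 4-bromo-2,6-dimethoxyphenol
Product: 2 5-bromo-1,3-dimethoxy-2-(methoxymethoxy)benzene
Conditions: MOMCl, K2CO3, acetone, 0 °C to rt
Reagents that add atoms: chloromethyl methyl ether (MOMCl), COCCl
Why: Williamson-type O-alkylation (MOM protection) masks the acidic OH of ring C so that the aryl Grignard reagent of step 2 can be made; no stereocentre is involved.

**Step 2**
Reactants: 2 5-bromo-1,3-dimethoxy-2-(methoxymethoxy)benzene; 3 (S)-propylene oxide
Product: 5 (2S)-1-[3,5-dimethoxy-4-(methoxymethoxy)phenyl]propan-2-ol, via arylmagnesium bromide 4 (not isolated)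
Conditions: Mg turnings, THF, 50 °C; then CuI (10 mol %), 3, −30 °C to 0 °C; aq NH4Cl
Reagents that add atoms: none
Why: Copper-catalysed opening of a terminal epoxide by an aryl Grignard reagent is an SN2 attack at the unsubstituted CH2, so the stereocentre of 3 is not touched and appears in 5 as (S).

**Step 3**
Reactants: 5 (2S)-1-[3,5-dimethoxy-4-(methoxymethoxy)phenyl]propan-2-ol; 6 5-bromo-2-hydroxy-3-methoxybenzaldehyde
Product: 7 5-bromo-2-{[(2R)-1-[3,5-dimethoxy-4-(methoxymethoxy)phenyl]propan-2-yl]oxy}-3-methoxybenzaldehyde
Conditions: PPh3, DIAD, THF, 0 °C to rt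
Reagents that add atoms: none
Why: In this Mitsunobu etherification the single, acidic phenol OH of 6 (ortho-formyl, para-bromo) displaces the oxyphosphonium group of the secondary alcohol by SN2 with inversion, which turns (S)-5 into the (R)-configured ether carbon that becomes C3 and leaves no regiochemical choice on ring A.

**Step 4**
Reactants: 7 5-bromo-2-{[(2R)-1-[3,5-dimethoxy-4-(methoxymethoxy)phenyl]propan-2-yl]oxy}-3-methoxybenzaldehyde
Product: 9 5-bromo-2-{[(2R)-1-(4-hydroxy-3,5-dimethoxyphenyl)propan-2-yl]oxy}-3-methoxyphenol, via aryl formate 8 (not isolated)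
Conditions: mCPBA, CH2Cl2, 0 °C to rt; then HCl (cat.), MeOH, 45 °C
Reagents that add atoms: 3-chloroperbenzoic acid (mCPBA), OOC(=O)c1cccc(Cl)c1
Why: Baeyer–Villiger oxidation of an electron-rich ortho-alkoxybenzaldehyde goes with aryl migration to the aryl formate, and acid-catalysed methanolysis then removes the formate and the MOM acetal together, which is safe because no acid-sensitive alkene is present yet and the stereocentre has no acidifying neighbour.

**Step 5**
Reactants: 9 5-bromo-2-{[(2R)-1-(4-hydroxy-3,5-dimethoxyphenyl)propan-2-yl]oxy}-3-methoxyphenol; 10 (E)-prop-1-enylboronic acid pinacol ester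
Product: 11 4-[(2R)-2-{2-hydroxy-6-methoxy-4-[(E)-prop-1-enyl]phenoxy}propyl]-2,6-dimethoxyphenol
Conditions: Pd(dppf)Cl2 (3 mol %), K2CO3, 1,4-dioxane/H2O 4:1, 80 °C, argon
Reagents that add atoms: none
Why: Suzuki–Miyaura coupling of an aryl bromide with an alkenylboronate is stereoretentive, so the E geometry of 10 is carried over, and the free phenols are tolerated as phenoxides.

**Step 6**
Reactants: 11 4-[(2R)-2-{2-hydroxy-6-methoxy-4-[(E)-prop-1-enyl]phenoxy}propyl]-2,6-dimethoxyphenol
Product: 14 4-[(2R,3R)-5-methoxy-3-methyl-7-[(E)-prop-1-enyl]-2,3-dihydro-1,4-benzodioxin-2-yl]-2,6-dimethoxyphenol, via phenoxyl radical 12 (not isolated), via p-quinone methide 13 (not isolated)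
Conditions: laccase from Trametes versicolor (multicopper oxidase, cat.), O2 (1 atm), NaOAc buffer (0.1 M, pH 5.0)/EtOAc 1:1, vigorous stirring, 25 °C
Reagents that add atoms: none
Why: Proposed new method: the surface-exposed type 1 copper site of the laccase should take one electron from the most easily oxidised phenol, the 4-alkyl-2,6-dimethoxyphenol of ring C, to give phenoxyl radical 12, which has substituents on both ortho positions and on the para position and therefore should not couple but disproportionate, by loss of a benzylic hydrogen, into p-quinone methide 13 and one molecule of 11 that re-enters the cycle, while O2 ends as water. The closest known reaction types are the dehydrogenation of 4-alkyl-2,6-dimethoxyphenols to p-quinone methides with Ag2O followed by 1,6-addition of an oxygen nucleophile, and the laccase- or peroxidase-driven build-up of benzodioxane units from catechol-type lignin monomers, where the same internal capture of a p-quinone methide by the neighbouring phenol OH outruns the addition of water. Ring B closes by a 6-exo-trig oxa-1,6-conjugate addition of the ring A OH (the later O1) to the exocyclic methine carbon (the later C2), which forms the O1–C2 bond and rearomatises ring C. The new stereocentre C2 is controlled by the (R)-centre C3: allylic 1,3-strain should hold the C3–H bond in the plane of the dienone, the tethered OH then reaches only one face, H2 and H3 come out anti, and this trans-(2R,3R) isomer with both substituents equatorial is also the thermodynamic one, since the free para-OH allows ring B to reopen to 13 and close again. The step needs chemoselectivity among two phenols and one alkene, and the substrate secures it: the ring A phenol has only one ortho oxygen, hence the higher oxidation potential, and no para alkyl group from which a quinone methide could form, and the E-propenyl group is conjugated only with the etherified O4 and so stays outside phenoxyl radical chemistry, whereas quinone oxidants such as DDQ are known to attack such propenylarenes. In one operation on the unprotected substrate the step thus delivers the benzylic C–H oxidation, the C–O bond, ring B and the second stereocentre, and the two-phase medium should keep 13 away from water.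

**Compound list**
1 | 4-bromo-2,6-dimethoxyphenol | COc1cc(Br)cc(OC)c1O | starting material
2 | 5-bromo-1,3-dimethoxy-2-(methoxymethoxy)benzene | COCOc1c(OC)cc(Br)cc1OC | intermediate
3 | (S)-propylene oxide, (2S)-2-methyloxirane | C[C@H]1CO1 | starting material
4 | [3,5-dimethoxy-4-(methoxymethoxy)phenyl]magnesium bromide | COCOc1c(OC)cc([Mg]Br)cc1OC | intermediate
5 | (2S)-1-[3,5-dimethoxy-4-(methoxymethoxy)phenyl]propan-2-ol | C[C@H](O)Cc1cc(OC)c(OCOC)c(OC)c1 | intermediate
6 | 5-bromo-2-hydroxy-3-methoxybenzaldehyde | COc1cc(Br)cc(C=O)c1O | starting material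
7 | 5-bromo-2-{[(2R)-1-[3,5-dimethoxy-4-(methoxymethoxy)phenyl]propan-2-yl]oxy}-3-methoxybenzaldehyde | COc1cc(Br)cc(C=O)c1O[C@H](C)Cc1cc(OC)c(OCOC)c(OC)c1 | intermediate
8 | 5-bromo-2-{[(2R)-1-[3,5-dimethoxy-4-(methoxymethoxy)phenyl]propan-2-yl]oxy}-3-methoxyphenyl formate | COc1cc(Br)cc(OC=O)c1O[C@H](C)Cc1cc(OC)c(OCOC)c(OC)c1 | intermediate
9 | 5-bromo-2-{[(2R)-1-(4-hydroxy-3,5-dimethoxyphenyl)propan-2-yl]oxy}-3-methoxyphenol | COc1cc(Br)cc(O)c1O[C@H](C)Cc1cc(OC)c(O)c(OC)c1 | intermediate
10 | (E)-prop-1-enylboronic acid pinacol ester | C/C=C/B1OC(C)(C)C(C)(C)O1 | starting material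
11 | 4-[(2R)-2-{2-hydroxy-6-methoxy-4-[(E)-prop-1-enyl]phenoxy}propyl]-2,6-dimethoxyphenol | C/C=C/c1cc(OC)c(O[C@H](C)Cc2cc(OC)c(O)c(OC)c2)c(O)c1 | intermediate
12 | ring C phenoxyl radical of 11 | C/C=C/c1cc(OC)c(O[C@H](C)Cc2cc(OC)c([O])c(OC)c2)c(O)c1 | intermediate
13 | 4-[(2R)-2-{2-hydroxy-6-methoxy-4-[(E)-prop-1-enyl]phenoxy}propylidene]-2,6-dimethoxycyclohexa-2,5-dien-1-one | C/C=C/c1cc(OC)c(O[C@H](C)C=C2C=C(OC)C(=O)C(OC)=C2)c(O)c1 | intermediate
14 | 4-[(2R,3R)-5-methoxy-3-methyl-7-[(E)-prop-1-enyl]-2,3-dihydro-1,4-benzodioxin-2-yl]-2,6-dimethoxyphenol (CNP0227775.1) | C/C=C/c1cc(OC)c2c(c1)O[C@H](c1cc(OC)c(O)c(OC)c1)[C@@H](C)O2 | target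

**Total step count:** 6
**Longest linear sequence:** 6 steps (1 → 2 → 5 → 7 → 9 → 11 → 14)

**Three steps most likely to fail**

Step 6 (the labelled step). Several processes may go wrong:
- turnover at the liquid–liquid interface may be slow;
- phenoxyl radicals may couple intermolecularly instead of disproportionating;
- water may capture the quinone methide;
- the quinone methide may tautomerise to the enol ether, which would erode C3;
- the phenol of the product may be oxidised further.

The fallback uses known chemistry, a stoichiometric chemical oxidant and another order of events. It sets out from 9, before the alkene is present. Ag2O (CH2Cl2, dark, rt) dehydrogenates the 4-alkyl-2,6-dimethoxyphenol to the bromo p-quinone methide F1. This closes by the same 6-exo-trig 1,6-addition to the trans-bromobenzodioxane F2. A Suzuki–Miyaura coupling of F2 with 10 under the conditions of step 5 comes back to the route at 14.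

Step 3. The phenol carries two ortho substituents, so displacement may be slow. The oxyphosphonium salt may undergo β-elimination to a propenylarene. The electron-rich ring C may participate (phenonium pathway), which would erode the inversion. The fallback separates activation from displacement and sets out from 5. MsCl and Et3N (CH2Cl2, 0 °C) give the isolated (S)-mesylate F3. Treating F3 with 6 and Cs2CO3 in DMF at 50 °C is a Williamson ether synthesis that proceeds with inversion, and it comes back to the route at 7.

Step 5. Oxidative addition of the electron-rich, phenoxide-bearing aryl bromide may be sluggish. The alkenylboronate may protodeboronate, and the diphenol may be oxidised by air in hot base. The fallback avoids cross-coupling by carrying the three-carbon chain from the start, and it sets out from 5. Mitsunobu etherification with commercial 5-allyl-2-hydroxy-3-methoxybenzaldehyde gives the allyl aldehyde F4. An acid Dakin-type oxidation (H2O2, H2SO4 cat., MeOH, rt) leaves the isolated alkene alone and also cleaves the formate and the MOM group, giving the allyl diphenol F5. RuHCl(CO)(PPh3)3 (cat.) in toluene at 80 °C isomerises the allyl group to the conjugated E-propenyl group, and this comes back to the route at 11.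

**Further compounds**
F1 | step 6 | 4-[(2R)-2-(4-bromo-2-hydroxy-6-methoxyphenoxy)propylidene]-2,6-dimethoxycyclohexa-2,5-dien-1-one | COc1cc(Br)cc(O)c1O[C@H](C)C=C1C=C(OC)C(=O)C(OC)=C1
F2 | step 6 | 4-[(2R,3R)-7-bromo-5-methoxy-3-methyl-2,3-dihydro-1,4-benzodioxin-2-yl]-2,6-dimethoxyphenol | Brc1cc(OC)c2c(c1)O[C@H](c1cc(OC)c(O)c(OC)c1)[C@@H](C)O2
F3 | step 3 | (2S)-1-[3,5-dimethoxy-4-(methoxymethoxy)phenyl]propan-2-yl methanesulfonate | C[C@H](OS(C)(=O)=O)Cc1cc(OC)c(OCOC)c(OC)c1
F4 | step 5 | 5-allyl-2-{[(2R)-1-[3,5-dimethoxy-4-(methoxymethoxy)phenyl]propan-2-yl]oxy}-3-methoxybenzaldehyde | C=CCc1cc(OC)c(O[C@H](C)Cc2cc(OC)c(OCOC)c(OC)c2)c(C=O)c1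
F5 | step 5 | 4-[(2R)-2-(4-allyl-2-hydroxy-6-methoxyphenoxy)propyl]-2,6-dimethoxyphenol | C=CCc1cc(OC)c(O[C@H](C)Cc2cc(OC)c(O)c(OC)c2)c(O)c1
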